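**Retrosynthetic overview**
- Feature (flavonoid numbering: O1, C2, C3, C4 in ring C). C3 is bonded to an oxygen, a hydrogen, the C4 carbonyl carbon and the oxygenated benzylic carbon C2. This is the pattern left when the carbene carbon of an aryl diazomethyl ketone has taken up the O–H of an alcohol and the C=O of an aldehyde.
- First cut: O1–C2 of ring C, closed late by an invertive phenol/benzylic alcohol condensation. This opens ring C to a syn 2-alkoxy-3-hydroxy ketone.
- Key cut: C3–O and C2–C3 together. The pieces are the ring A diazoketone, 4-methoxybenzyl alcohol (which leaves O3 masked and the C2 hydroxyl free) and the ring B aldehyde. The aldehyde is taken as vanillin acetate, so that the formyl group is electrophilic enough.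
- Ring A block from 2,4,6-trihydroxyacetophenone: para O-prenylation, monosilylation of one ortho OH (the later O1), chelate-directed aromatic Claisen rearrangement (1,1-dimethylallyl group at the later C6), MOM protection, deacylative diazo transfer.
- Ring order: rings A and B are bought in. Ring C is the only ring formed, two steps after the key step.

Key step: step 6

Assumption: the sense of induction of the phosphoric acid cannot be derived for this trio of partners; the first run would show which enantiomer of the acid gives the drawn configuration.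

**Step 1**
Reactants: 1 2,4,6-trihydroxyacetophenone (dried); 2 3-methylbut-2-en-1-ol (prenol)
Product: 3 1-[2,6-dihydroxy-4-(3-methylbut-2-enyloxy)phenyl]ethanone
Conditions: PPh3 (1.05 equiv), DIAD (1.05 equiv), THF, 0 °C to rt
Reagents that add atoms: none
Why: Mitsunobu etherification: the hydroxyl para to the acetyl group is the most acidic and the only one not hydrogen-bonded to the carbonyl oxygen, so one equivalent of reagents should alkylate it alone, and the redox condensation gives the O-prenyl ether without the C-alkylation typical of phloroglucinol anions and prenyl halides.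

**Step 2**
Reactants: 3 1-[2,6-dihydroxy-4-(3-methylbut-2-enyloxy)phenyl]ethanone
Product: 4 1-[2-hydroxy-4-(3-methylbut-2-enyloxy)-6-(triisopropylsilyloxy)phenyl]ethanone
Conditions: TIPSCl (1.1 equiv), imidazole (2.5 equiv), DMF, rt
Reagents that add atoms: triisopropylsilyl chloride, CC(C)[Si](Cl)(C(C)C)C(C)C
Why: Silyl ether formation: the two ortho hydroxyls are equivalent, and once one carries the bulky silyl group the other is locked in the chelate with the acetyl oxygen and no longer reacts with the hindered chloride, so the future O1 is set apart from the two oxygens that will flank C6.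

**Step 3**
Reactants: 4 1-[2-hydroxy-4-(3-methylbut-2-enyloxy)-6-(triisopropylsilyloxy)phenyl]ethanone
Product: 6 1-[2,4-dihydroxy-3-(2-methylbut-3-en-2-yl)-6-(triisopropylsilyloxy)phenyl]ethanone, via ortho-dienone 5 (not isolated)
Conditions: N,N-diethylaniline, 190 °C, argon, sealed tube, short reaction time
Reagents that add atoms: none
Why: Aromatic Claisen rearrangement: the [3,3] shift carries the tertiary allyl terminus to the ring carbon between the chelated hydroxyl and the ether oxygen (the later C6), because the O–H···O=C chelate favours the Kekulé structure with a double bond between these two carbons (the regiochemistry known for 4-allyloxy-2-hydroxyacetophenones), the silyl ether screens the other ortho carbon, and the acetyl-blocked para position prevents a follow-up Cope shift from ending in a normal prenyl isomer, so 5 simply enolises to 6.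

**Step 4**
Reactants: 6 1-[2,4-dihydroxy-3-(2-methylbut-3-en-2-yl)-6-(triisopropylsilyloxy)phenyl]ethanone
Product: 7 1-[2,4-bis(methoxymethoxy)-3-(2-methylbut-3-en-2-yl)-6-(triisopropylsilyloxy)phenyl]ethanone
Conditions: NaH (2.4 equiv), MOMCl (2.6 equiv), THF/DMF, 0 °C to rt
Reagents that add atoms: chloromethyl methyl ether (MOMCl), COCCl
Why: Williamson-type O-alkylation of the two sodium phenoxides by the small and very reactive chloromethyl ether, which reaches even the oxygen wedged between the quaternary carbon and the acetyl group; the phenols are far more acidic than the methyl ketone, so the measured amount of NaH leaves the ketone and the silyl ether alone.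

**Step 5**
Reactants: 7 1-[2,4-bis(methoxymethoxy)-3-(2-methylbut-3-en-2-yl)-6-(triisopropylsilyloxy)phenyl]ethanone
Product: 9 2-diazo-1-[2,4-bis(methoxymethoxy)-3-(2-methylbut-3-en-2-yl)-6-(triisopropylsilyloxy)phenyl]ethanone, via trifluoroacetyl diketone 8 (not isolated)
Conditions: LiHMDS, THF, –78 °C; CF3CO2CH2CF3, –78 °C; aq NH4Cl; then p-ABSA, Et3N, H2O (1 equiv), MeCN, rt
Reagents that add atoms: 2,2,2-trifluoroethyl trifluoroacetate, O=C(OCC(F)(F)F)C(F)(F)F (its CF3CO group stands in 8 only); 4-acetamidobenzenesulfonyl azide (p-ABSA), CC(=O)Nc1ccc(cc1)S(=O)(=O)N=[N+]=[N-] (the two nitrogen atoms of 9)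
Why: Detrifluoroacetylative diazo transfer (Danheiser variant of the Regitz reaction): the methyl group is the only enolisable position, its trifluoroacetylation to 8 makes the carbon acidic enough for azide transfer under Et3N, and loss of the trifluoroacetyl group on the sulfonamide leaves the terminal diazoketone.

**Step 6**
Reactants: 9 2-diazo-1-[2,4-bis(methoxymethoxy)-3-(2-methylbut-3-en-2-yl)-6-(triisopropylsilyloxy)phenyl]ethanone; 10 4-methoxybenzyl alcohol; 11 4-formyl-2-methoxyphenyl acetate (vanillin acetate)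
Product: 14 (2R,3S)-3-(4-acetoxy-3-methoxyphenyl)-1-[2,4-bis(methoxymethoxy)-3-(2-methylbut-3-en-2-yl)-6-(triisopropylsilyloxy)phenyl]-3-hydroxy-2-(4-methoxybenzyloxy)propan-1-one (syn), via oxonium ylide 12 (not isolated), via Z-enol 13 (not isolated)
Conditions: Rh2(OAc)4 (2 mol%), TRIP [3,3'-bis(2,4,6-triisopropylphenyl)-1,1'-binaphthyl-2,2'-diyl hydrogen phosphate] (10 mol%, antipode giving the 2R,3S adduct), 10 (3 equiv), 11 (2 equiv), 4 Å MS, CH2Cl2, –20 °C, 9 added by syringe pump over 4 h
Reagents that add atoms: none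
Why: Rh2(OAc)4 expels N2 from 9 to give a rhodium-bound ketocarbene whose carbon (the later C3) is attacked by the hydroxyl oxygen of 10, and the resulting ylide 12 relaxes to Z-enol 13, which adds through C3 to the formyl carbon of 11 (the later C2) before a 1,2-proton shift can give plain O–H insertion. The closest known reaction type is the dirhodium/chiral phosphoric acid three-component trapping of alcohol-derived oxonium ylides, aldol-type with aryl aldehydes and Mannich-type with diazoacetophenones. No ring closes, and only the C3–O and C2–C3 bonds are made. Both stereocentres arise in one cyclic transition state in which the acid binds the enol O–H through P=O and the aldehyde through P–OH: the Z-enol geometry (the doubly ortho-substituted aryl group cis to H) translates into the syn relation, and the 3,3'-aryl pockets of the chosen acid enantiomer select the face, hence (2R,3S). The step needs intermolecular capture of the carbene in preference to attack by the ortho oxygens, which is served by the weakly nucleophilic, shielded silyl ether oxygen on one side, the acetal oxygen wedged between the quaternary carbon and the acyl group on the other, the excess of 10 and the slow addition of 9. The acetoxy group para to the formyl group makes 11 clearly more electrophilic than an ether-protected vanillin, which lets the aldol trapping keep pace with the proton shift.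

**Step 7**
Reactants: 14 the syn aldol-type adduct of step 6
Product: 15 (2R,3S)-3-(4-acetoxy-3-methoxyphenyl)-3-hydroxy-1-[6-hydroxy-2,4-bis(methoxymethoxy)-3-(2-methylbut-3-en-2-yl)phenyl]-2-(4-methoxybenzyloxy)propan-1-one
Conditions: TBAF/AcOH (1:1, 1.2 equiv), THF, 0 °C
Reagents that add atoms: none
Why: Fluoride-induced cleavage of the aryl silyl ether, much faster than attack on any other group; acetic acid buffers the phenoxide so that retro-aldol cleavage, epimerisation at C3 and acetate migration should not set in.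

**Step 8**
Reactants: 15 the free phenol of step 7
Product: 16 (2R,3R)-2-(4-acetoxy-3-methoxyphenyl)-3-(4-methoxybenzyloxy)-5,7-bis(methoxymethoxy)-6-(2-methylbut-3-en-2-yl)chroman-4-one
Conditions: PPh3 (1.5 equiv), DIAD (1.5 equiv), THF (0.02 M), 0 °C to rt
Reagents that add atoms: none
Why: Intramolecular Mitsunobu etherification, an established closure of 2'-hydroxy-β-hydroxydihydrochalcones to 3-oxygenated flavanones: PPh3/DIAD activate the only free alcohol (at C2) and the only free phenol (at C8a, acidified by the ortho carbonyl) displaces it in a 6-exo-tet SN2 process, so C2 is inverted from S to R while C3 is untouched, the acetoxy group on ring B disfavours ionisation, and the 2,3-trans product is also the thermodynamically preferred one.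

**Step 9**
Reactants: 16 the 3-O-PMB flavanone of step 8
Product: 17 (2R,3R)-2-(4-acetoxy-3-methoxyphenyl)-3-hydroxy-5,7-bis(methoxymethoxy)-6-(2-methylbut-3-en-2-yl)chroman-4-one
Conditions: DDQ (1.5 equiv), CH2Cl2/pH 7 phosphate buffer (10:1), 0 °C to rt
Reagents that add atoms: none
Why: Oxidative cleavage of the 4-methoxybenzyl ether by DDQ (hydride abstraction from the electron-rich benzylic CH2, then hydrolysis), which under buffered conditions leaves the MOM acetals, the aryl acetate, the monosubstituted alkene and both stereocentres untouched.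

**Step 10**
Reactants: 17 the 3-hydroxyflavanone of step 9
Product: 18 (2R,3R)-3,5,7-trihydroxy-2-(4-hydroxy-3-methoxyphenyl)-6-(2-methylbut-3-en-2-yl)chroman-4-one (target)
Conditions: HCl (1.25 M in MeOH), 40 °C
Reagents that add atoms: none
Why: Acid-catalysed methanolysis removes both MOM acetals (acetal exchange) and the aryl acetate (transesterification) in one operation under conditions too mild to protonate the monosubstituted alkene, and the 2,3-trans arrangement, being the more stable one, is not at risk.

**Compound list**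
1 | 2,4,6-trihydroxyacetophenone | CC(=O)c1c(O)cc(O)cc1O | starting material
2 | 3-methylbut-2-en-1-ol (prenol) | CC(C)=CCO | starting material
3 | 1-[2,6-dihydroxy-4-(3-methylbut-2-enyloxy)phenyl]ethanone | CC(=O)c1c(O)cc(OCC=C(C)C)cc1O | intermediate
4 | 1-[2-hydroxy-4-(3-methylbut-2-enyloxy)-6-(triisopropylsilyloxy)phenyl]ethanone | CC(=O)c1c(O)cc(OCC=C(C)C)cc1O[Si](C(C)C)(C(C)C)C(C)C | intermediate
5 | 4-acetyl-3-hydroxy-2-(2-methylbut-3-en-2-yl)-5-(triisopropylsilyloxy)cyclohexa-3,5-dien-1-one (racemic ortho-dienone, not isolated) | CC(=O)C1=C(O)C(C(C)(C)C=C)C(=O)C=C1O[Si](C(C)C)(C(C)C)C(C)C | intermediate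
6 | 1-[2,4-dihydroxy-3-(2-methylbut-3-en-2-yl)-6-(triisopropylsilyloxy)phenyl]ethanone | CC(=O)c1c(O)c(C(C)(C)C=C)c(O)cc1O[Si](C(C)C)(C(C)C)C(C)C | intermediate
7 | 1-[2,4-bis(methoxymethoxy)-3-(2-methylbut-3-en-2-yl)-6-(triisopropylsilyloxy)phenyl]ethanone | CC(=O)c1c(OCOC)c(C(C)(C)C=C)c(OCOC)cc1O[Si](C(C)C)(C(C)C)C(C)C | intermediate
8 | 1-[2,4-bis(methoxymethoxy)-3-(2-methylbut-3-en-2-yl)-6-(triisopropylsilyloxy)phenyl]-4,4,4-trifluorobutane-1,3-dione (not isolated) | O=C(CC(=O)C(F)(F)F)c1c(OCOC)c(C(C)(C)C=C)c(OCOC)cc1O[Si](C(C)C)(C(C)C)C(C)C | intermediate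
9 | 2-diazo-1-[2,4-bis(methoxymethoxy)-3-(2-methylbut-3-en-2-yl)-6-(triisopropylsilyloxy)phenyl]ethanone | C=CC(C)(C)c1c(OCOC)cc(O[Si](C(C)C)(C(C)C)C(C)C)c(c1OCOC)C(=O)C=[N+]=[N-] | intermediate
10 | 4-methoxybenzyl alcohol | COc1ccc(CO)cc1 | starting material
11 | 4-formyl-2-methoxyphenyl acetate (vanillin acetate) | CC(=O)Oc1ccc(C=O)cc1OC | starting material
12 | oxonium ylide from the carbene of 9 and alcohol 10 (not isolated) | C=CC(C)(C)c1c(OCOC)cc(O[Si](C(C)C)(C(C)C)C(C)C)c(c1OCOC)C(=O)[CH-][OH+]Cc1ccc(OC)cc1 | intermediate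
13 | (Z)-1-[2,4-bis(methoxymethoxy)-3-(2-methylbut-3-en-2-yl)-6-(triisopropylsilyloxy)phenyl]-2-(4-methoxybenzyloxy)ethen-1-ol (not isolated) | O/C(c1c(OCOC)c(C(C)(C)C=C)c(OCOC)cc1O[Si](C(C)C)(C(C)C)C(C)C)=C\OCc1ccc(OC)cc1 | intermediate
14 | (2R,3S)-3-(4-acetoxy-3-methoxyphenyl)-1-[2,4-bis(methoxymethoxy)-3-(2-methylbut-3-en-2-yl)-6-(triisopropylsilyloxy)phenyl]-3-hydroxy-2-(4-methoxybenzyloxy)propan-1-one | C=CC(C)(C)c1c(OCOC)cc(O[Si](C(C)C)(C(C)C)C(C)C)c(c1OCOC)C(=O)[C@H](OCc1ccc(OC)cc1)[C@@H](O)c1ccc(OC(C)=O)c(OC)c1 | intermediate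
15 | (2R,3S)-3-(4-acetoxy-3-methoxyphenyl)-3-hydroxy-1-[6-hydroxy-2,4-bis(methoxymethoxy)-3-(2-methylbut-3-en-2-yl)phenyl]-2-(4-methoxybenzyloxy)propan-1-one | C=CC(C)(C)c1c(OCOC)cc(O)c(c1OCOC)C(=O)[C@H](OCc1ccc(OC)cc1)[C@@H](O)c1ccc(OC(C)=O)c(OC)c1 | intermediate
16 | (2R,3R)-2-(4-acetoxy-3-methoxyphenyl)-3-(4-methoxybenzyloxy)-5,7-bis(methoxymethoxy)-6-(2-methylbut-3-en-2-yl)chroman-4-one | C=CC(C)(C)c1c(OCOC)cc2c(c1OCOC)C(=O)[C@H](OCc1ccc(OC)cc1)[C@@H](c1ccc(OC(C)=O)c(OC)c1)O2 | intermediate
17 | (2R,3R)-2-(4-acetoxy-3-methoxyphenyl)-3-hydroxy-5,7-bis(methoxymethoxy)-6-(2-methylbut-3-en-2-yl)chroman-4-one | C=CC(C)(C)c1c(OCOC)cc2c(c1OCOC)C(=O)[C@H](O)[C@@H](c1ccc(OC(C)=O)c(OC)c1)O2 | intermediate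
18 | (2R,3R)-3,5,7-trihydroxy-2-(4-hydroxy-3-methoxyphenyl)-6-(2-methylbut-3-en-2-yl)chroman-4-one | C=CC(C)(C)c1c(O)cc2c(c1O)C(=O)[C@H](O)[C@@H](c1ccc(O)c(OC)c1)O2 | target

**Total step count:** 10. **Longest linear sequence:** 10 steps (1 to 18); 2, 10 and 11 are bought.

**Steps most likely to fail**

**1. Step 6.**
- What may go wrong:
  - the ortho acetal or silyl ether oxygen intercepts the carbene;
  - acid-induced loss of nitrogen takes place with participation of an ortho oxygen;
  - a premature proton shift gives plain O–H insertion;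
  - syn/anti or facial control is weak.
- The fallback sets out from 7 and comes back to the route at 18. It builds the C2/C3 pair by nucleophilic asymmetric epoxidation of a chalcone instead of by carbene chemistry.
- Commercial vanillin is protected (MOMCl, iPr2NEt, CH2Cl2) as 3-methoxy-4-(methoxymethoxy)benzaldehyde F1.
- The ketone 7 is enolised (LiHMDS, THF, –78 °C) and added to this aldehyde to give the racemic β-hydroxy ketone F2.
- MsCl/Et3N converts it into the mesylate F3, which DBU eliminates in the same flask to the (E)-chalcone F4.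
- Juliá–Colonna epoxidation (poly-L-leucine, urea–H2O2, DBU, THF) is a hydroperoxide conjugate addition that ignores the isolated vinyl group. It should give the (2R,3S)-epoxy ketone F5.
- Buffered fluoride (TBAF/AcOH) frees the phenolic epoxy ketone F6.
- A trace of acid (PPTS, CH2Cl2) lets the phenol oxygen open the oxirane at the benzylic carbon with inversion. This 6-endo opening is favoured by the electron-rich ring B and gives the (2R,3R)-tris-MOM 3-hydroxyflavanone F7.
- The conditions of step 10 convert F7 into 18.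

**2. Step 3.**
- What may go wrong:
  - the allyl group migrates to the ortho carbon next to the silyl ether;
  - the prenyl group is lost thermally;
  - the freshly formed ortho-allylphenol isomerises or cyclises on prolonged heating.
- The fallback sets out from 3 and comes back at 6. Regiocontrol then comes from symmetry instead of from the chelate.
- The rearrangement is run on 3 itself (N,N-diethylaniline, 190 °C), where both ortho carbons are equivalent. It gives 1-[2,4,6-trihydroxy-3-(2-methylbut-3-en-2-yl)phenyl]ethanone F8.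
- TIPSCl/imidazole should then select the only hydroxyl that does not stand next to the quaternary carbon, which gives 6.

**3. Step 8.**
- What may go wrong:
  - β-elimination of the activated carbinol across C2–C3;
  - ionisation at C2 that erodes the inversion.
- The fallback sets out from 15 and comes back at 16. It replaces the stereospecific displacement by a substrate-controlled, reversible closure.
- Neutral methanolysis of the aryl acetate (NH4OAc, aq MeOH, rt) gives the 4-hydroxybenzylic alcohol F9.
- Warming in a weakly acidic, ionising medium (HFIP/CH2Cl2, 40 °C) removes water to give the para-quinone methide F10.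
- The C8a hydroxyl adds to C2 of the quinone methide (oxa-1,6-addition, six-membered ring) to give the 4'-hydroxy 3-O-PMB flavanone F11. The C3 substituent and the reversibility of the addition both favour the 2,3-trans arrangement.
- Ac2O/pyridine then returns the material to 16.

**Further compounds**
F1 | step 6 | 3-methoxy-4-(methoxymethoxy)benzaldehyde | COCOc1ccc(C=O)cc1OC
F2 | step 6 | racemic 1-[2,4-bis(methoxymethoxy)-3-(2-methylbut-3-en-2-yl)-6-(triisopropylsilyloxy)phenyl]-3-hydroxy-3-[3-methoxy-4-(methoxymethoxy)phenyl]propan-1-one | C=CC(C)(C)c1c(OCOC)cc(O[Si](C(C)C)(C(C)C)C(C)C)c(c1OCOC)C(=O)CC(O)c1ccc(OCOC)c(OC)c1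
F3 | step 6 | methanesulfonate of F2 (racemic, not isolated) | C=CC(C)(C)c1c(OCOC)cc(O[Si](C(C)C)(C(C)C)C(C)C)c(c1OCOC)C(=O)CC(OS(C)(=O)=O)c1ccc(OCOC)c(OC)c1
F4 | step 6 | (E)-1-[2,4-bis(methoxymethoxy)-3-(2-methylbut-3-en-2-yl)-6-(triisopropylsilyloxy)phenyl]-3-[3-methoxy-4-(methoxymethoxy)phenyl]prop-2-en-1-one | C=CC(C)(C)c1c(OCOC)cc(O[Si](C(C)C)(C(C)C)C(C)C)c(c1OCOC)C(=O)/C=C/c1ccc(OCOC)c(OC)c1
F5 | step 6 | [2,4-bis(methoxymethoxy)-3-(2-methylbut-3-en-2-yl)-6-(triisopropylsilyloxy)phenyl]{(2R,3S)-3-[3-methoxy-4-(methoxymethoxy)phenyl]oxiran-2-yl}methanone | C=CC(C)(C)c1c(OCOC)cc(O[Si](C(C)C)(C(C)C)C(C)C)c(c1OCOC)C(=O)[C@@H]2O[C@H]2c3ccc(OCOC)c(OC)c3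
F6 | step 6 | [6-hydroxy-2,4-bis(methoxymethoxy)-3-(2-methylbut-3-en-2-yl)phenyl]{(2R,3S)-3-[3-methoxy-4-(methoxymethoxy)phenyl]oxiran-2-yl}methanone | C=CC(C)(C)c1c(OCOC)cc(O)c(c1OCOC)C(=O)[C@@H]2O[C@H]2c3ccc(OCOC)c(OC)c3
F7 | step 6 | (2R,3R)-3-hydroxy-5,7-bis(methoxymethoxy)-2-[3-methoxy-4-(methoxymethoxy)phenyl]-6-(2-methylbut-3-en-2-yl)chroman-4-one | C=CC(C)(C)c1c(OCOC)cc2c(c1OCOC)C(=O)[C@H](O)[C@@H](c1ccc(OCOC)c(OC)c1)O2
F8 | step 3 | 1-[2,4,6-trihydroxy-3-(2-methylbut-3-en-2-yl)phenyl]ethanone | CC(=O)c1c(O)cc(O)c(C(C)(C)C=C)c1O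
F9 | step 8 | (2R,3S)-3-hydroxy-3-(4-hydroxy-3-methoxyphenyl)-1-[6-hydroxy-2,4-bis(methoxymethoxy)-3-(2-methylbut-3-en-2-yl)phenyl]-2-(4-methoxybenzyloxy)propan-1-one | C=CC(C)(C)c1c(OCOC)cc(O)c(c1OCOC)C(=O)[C@H](OCc1ccc(OC)cc1)[C@@H](O)c1ccc(O)c(OC)c1
F10 | step 8 | para-quinone methide from F9 by loss of water (C3 configuration kept, not isolated) | C=CC(C)(C)c1c(OCOC)cc(O)c(c1OCOC)C(=O)[C@H](OCc1ccc(OC)cc1)C=C1C=CC(=O)C(OC)=C1
F11 | step 8 | (2R,3R)-2-(4-hydroxy-3-methoxyphenyl)-3-(4-methoxybenzyloxy)-5,7-bis(methoxymethoxy)-6-(2-methylbut-3-en-2-yl)chroman-4-one | C=CC(C)(C)c1c(OCOC)cc2c(c1OCOC)C(=O)[C@H](OCc1ccc(OC)cc1)[C@@H](c1ccc(O)c(OC)c1)O2
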